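**Retrosynthetic overview**

- Methylarzanol 25 comes from arene 23 by removal of two silyl ethers and hydrolysis of the dioxolane that masks the acetyl group.
- The strategy rests on ring A: oxygens at Ar-C2, Ar-C4 and Ar-C6 alternate with three different carbon groups, the CH2 bridge to pyranone C3 at Ar-C1, prenyl at Ar-C3 and acetyl at Ar-C5. Ring A is therefore built last from cyclobutenone 14 and siloxyalkyne 18, forming Ar-C6 to Ar-C5, Ar-C4 to Ar-C3 and Ar-C6 to Ar-C1.
- Cyclobutenone 14 comes from the [2+2] addition of the ketene of pyranonylpropanoic acid 8 to prenyl siloxyalkyne 11. Both siloxyalkynes come from esters by Kowalski homologation.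
- The pyranone is made first: γ-acylation of a β-keto ester dianion, lactonization, Michael addition at pyranone C3 and O-methylation to the 2-methoxy-4-pyranone.
- Ring order: pyranone ring, then the four-membered ring of 14 (consumed again), then benzene ring A.

Key step: step 10

Assumption: the target is achiral, so cyclobutenone 14 is carried as the racemate; the side-chain acid is carried as an allyl ester because the triflic acid released in the O-methylation would cleave a tert-butyl ester.

**Route**

Step 1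
Reactants: 1 methyl 3-oxopentanoate; 2 N-methoxy-N-methylpropanamide
Product: 3 methyl 4-methyl-3,5-dioxoheptanoate
Conditions: LiN(iPr)2 (2.1 equiv), THF, −78 to 0 °C; then 2, 0 °C; aq HCl work-up
Reagents that add atoms: none
Why: Huckin–Weiler γ-acylation, in which the 2,4-dianion of the β-keto ester reacts at its more nucleophilic C4 with the Weinreb amide, whose tetrahedral adduct survives until work-up and prevents over-addition.

Step 2
Reactants: 3 methyl 4-methyl-3,5-dioxoheptanoate
Product: 4 6-ethyl-4-hydroxy-5-methyl-2H-pyran-2-one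
Conditions: DBU, toluene, reflux; aq HCl work-up
Reagents that add atoms: none
Why: Base-mediated lactonization of the C5 enol oxygen onto the methyl ester, the standard cyclization of 3,5-dioxo esters to 4-hydroxy-2-pyranones, with loss of methanol.

Step 3
Reactants: 4 6-ethyl-4-hydroxy-5-methyl-2H-pyran-2-one; 5 allyl acrylate
Product: 6 allyl 3-(6-ethyl-4-hydroxy-5-methyl-2-oxo-2H-pyran-3-yl)propanoate
Conditions: DBU (0.2 equiv), MeCN, 60 °C
Reagents that add atoms: none
Why: Michael addition of a vinylogous acid that is carbon-nucleophilic at C3 (as with 4-hydroxycoumarin and cyclic 1,3-diones); C-alkylation is the thermodynamic outcome because the oxa-Michael adduct reverts.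

Step 4
Reactants: 6 allyl 3-(6-ethyl-4-hydroxy-5-methyl-2-oxo-2H-pyran-3-yl)propanoate
Product: 7 allyl 3-(6-ethyl-2-methoxy-5-methyl-4-oxo-4H-pyran-3-yl)propanoate
Conditions: MeOTf, CH2Cl2, rt; aq NaHCO3 work-up
Reagents that add atoms: methyl trifluoromethanesulfonate, COS(=O)(=O)C(F)(F)F
Why: Regioselective O-methylation, in which the neutral 4-hydroxy-2-pyranone is alkylated at the lactone carbonyl oxygen to a 4-hydroxy-2-methoxypyrylium ion that loses a proton to the 2-methoxy-4-pyranone, the known course for 3,5-disubstituted substrates with MeOTf; the allyl ester is inert to the triflic acid formed.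

Step 5
Reactants: 7 allyl 3-(6-ethyl-2-methoxy-5-methyl-4-oxo-4H-pyran-3-yl)propanoate
Product: 8 3-(6-ethyl-2-methoxy-5-methyl-4-oxo-4H-pyran-3-yl)propanoic acid
Conditions: Pd(PPh3)4 (cat.), PhNHMe, THF, rt
Reagents that add atoms: none
Why: Tsuji–Trost deallylation, in which zerovalent palladium ionizes the allyl ester and N-methylaniline captures the allyl group, releasing the acid under neutral conditions that leave the 2-methoxypyranone untouched.

Step 6
Reactants: 9 ethyl 4-methylpent-3-enoate
Product: 11 triisopropyl[(5-methylhex-4-en-1-yn-1-yl)oxy]silane, via lithium ynolate 10 (not isolated)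
Conditions: CH2Br2, lithium 2,2,6,6-tetramethylpiperidide (LiTMP, 2.2 equiv), THF, −78 °C; then n-BuLi, −78 °C to rt; then iPr3SiCl, −78 °C to rt
Reagents that add atoms: dibromomethane, BrCBr; triisopropylsilyl chloride, CC(C)[Si](Cl)(C(C)C)C(C)C
Why: Kowalski ester homologation, in which LiCHBr2 adds to the ester at −78 °C faster than it enolizes it, bromine–lithium exchange triggers a 1,2-shift to the lithium ynolate, and the bulky silyl chloride silylates the ynolate on oxygen.

Step 7
Reactants: 8 3-(6-ethyl-2-methoxy-5-methyl-4-oxo-4H-pyran-3-yl)propanoic acid; 11 triisopropyl[(5-methylhex-4-en-1-yn-1-yl)oxy]silane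
Product: 14 4-[(6-ethyl-2-methoxy-5-methyl-4-oxo-4H-pyran-3-yl)methyl]-2-(3-methylbut-2-en-1-yl)-3-[(triisopropylsilyl)oxy]cyclobut-2-en-1-one (racemic), via acid chloride 12 (not isolated), via ketene 13 (not isolated)
Conditions: 1-chloro-N,N,2-trimethylprop-1-en-1-amine, CH2Cl2, 0 °C; then slow addition to 11, Et3N, toluene, 0 °C to rt
Reagents that add atoms: none
Why: Ketene–alkyne [2+2] cycloaddition, in which the aldoketene released by Et3N is attacked at its carbonyl carbon by the prenyl-bearing alkyne carbon, placing prenyl at C2, the siloxy group at C3 and the pyranonylmethyl group at C4 (new C4 stereocenter racemic and erased later); the acyl chloride is made under neutral conditions and used cold at once so that the pyranone carbonyl oxygen has no time to capture it.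

Step 8
Reactants: 15 ethyl pyruvate
Product: 16 ethyl 2-methyl-1,3-dioxolane-2-carboxylate
Conditions: Me3SiOCH2CH2OSiMe3, Me3SiOTf (cat.), CH2Cl2, −78 to −20 °C
Reagents that add atoms: 1,2-bis(trimethylsiloxy)ethane, C[Si](C)(C)OCCO[Si](C)(C)C
Why: Noyori ketalization under aprotic conditions converts the electrophilic keto group into the dioxolane without transesterifying the ethyl ester.

Step 9
Reactants: 16 ethyl 2-methyl-1,3-dioxolane-2-carboxylate
Product: 18 2-methyl-2-{[(triisopropylsilyl)oxy]ethynyl}-1,3-dioxolane, via lithium ynolate 17 (not isolated)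
Conditions: CH2Br2, lithium 2,2,6,6-tetramethylpiperidide (LiTMP, 2.2 equiv), THF, −78 °C; then n-BuLi, −78 °C to rt; then iPr3SiCl, −78 °C to rt; chromatography on Et3N-deactivated silica
Reagents that add atoms: dibromomethane, BrCBr; triisopropylsilyl chloride, CC(C)[Si](Cl)(C(C)C)C(C)C
Why: Kowalski ester homologation as in step 6; the migrating carbon carries oxygen substituents, a case covered by α-alkoxy esters, and the ester has no α-hydrogen to lose.

Step 10
Reactants: 14 4-[(6-ethyl-2-methoxy-5-methyl-4-oxo-4H-pyran-3-yl)methyl]-2-(3-methylbut-2-en-1-yl)-3-[(triisopropylsilyl)oxy]cyclobut-2-en-1-one (racemic); 18 2-methyl-2-{[(triisopropylsilyl)oxy]ethynyl}-1,3-dioxolane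
Product: 23 6-ethyl-3-{[2-hydroxy-3-(2-methyl-1,3-dioxolan-2-yl)-5-(3-methylbut-2-en-1-yl)-4,6-bis(triisopropylsiloxy)phenyl]methyl}-2-methoxy-5-methyl-4H-pyran-4-one, via vinylketene 19 (not isolated), via vinylcyclobutenone 20 (not isolated), via dienylketene 21 (not isolated), via cyclohexadienone 22 (not isolated)
Conditions: 18 (1.5 equiv), toluene, 80 then 110 °C, sealed tube, argon
Reagents that add atoms: none
Why: Danheiser benzannulation: four-electron electrocyclic opening of 14 gives vinylketene 19, whose carbonyl carbon bonds to the ketal-bearing alkyne carbon of 18 in a [2+2] step to give 20. Adduct 20 reopens to dienylketene 21, which closes ring A by thermal disrotatory six-electron electrocyclization (Ar-C6 to Ar-C1), and dienone 22 tautomerizes to the phenol. The closest known reactions are the benzannulations of cyclobutenones with siloxyalkynes that give resorcinol monosilyl ethers; a hexasubstituted product this crowded extends that scope. No stereocenter is formed and the one in 14 is erased. The only selectivity needed is the regiochemistry of the [2+2] step, which the polarization of the siloxyalkyne secures (the carbon remote from oxygen is the nucleophile). Outward rotation of the C4 substituent of 14 keeps its CH2 group away from the ketene and so disfavours a 1,5-hydrogen shift.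

Step 11
Reactants: 23 6-ethyl-3-{[2-hydroxy-3-(2-methyl-1,3-dioxolan-2-yl)-5-(3-methylbut-2-en-1-yl)-4,6-bis(triisopropylsiloxy)phenyl]methyl}-2-methoxy-5-methyl-4H-pyran-4-one
Product: 25 methylarzanol, via triol ketal 24 (not isolated)
Conditions: Bu4NF, AcOH (1:1), THF, 0 °C; then 1 M HCl, THF–H2O, 0 °C to rt; argon
Reagents that add atoms: water, O
Why: Fluoride cleavage of the two aryl silyl ethers under acetic acid buffering (so that no phenoxide can add to the methoxypyranone), then acid-catalysed ketal hydrolysis, which should be very fast on the electron-rich ring and mild enough to spare the prenyl group and the 2-methoxypyranone.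

**Compound list**

1 | methyl 3-oxopentanoate | CCC(=O)CC(=O)OC | starting material
2 | N-methoxy-N-methylpropanamide | CCC(=O)N(C)OC | starting material
3 | methyl 4-methyl-3,5-dioxoheptanoate (racemic, enolizable) | COC(=O)CC(=O)C(C)C(=O)CC | intermediate
4 | 6-ethyl-4-hydroxy-5-methyl-2H-pyran-2-one | CCc1oc(=O)cc(O)c1C | intermediate
5 | allyl acrylate | C=CC(=O)OCC=C | starting material
6 | allyl 3-(6-ethyl-4-hydroxy-5-methyl-2-oxo-2H-pyran-3-yl)propanoate | CCc1oc(=O)c(CCC(=O)OCC=C)c(O)c1C | intermediate
7 | allyl 3-(6-ethyl-2-methoxy-5-methyl-4-oxo-4H-pyran-3-yl)propanoate | CCc1oc(OC)c(CCC(=O)OCC=C)c(=O)c1C | intermediate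
8 | 3-(6-ethyl-2-methoxy-5-methyl-4-oxo-4H-pyran-3-yl)propanoic acid | CCc1oc(OC)c(CCC(=O)O)c(=O)c1C | intermediate
9 | ethyl 4-methylpent-3-enoate | CCOC(=O)CC=C(C)C | starting material
10 | lithium 5-methylhex-4-en-1-yn-1-olate | [Li+].[O-]C#CCC=C(C)C | intermediate
11 | triisopropyl[(5-methylhex-4-en-1-yn-1-yl)oxy]silane | CC(C)=CCC#CO[Si](C(C)C)(C(C)C)C(C)C | intermediate
12 | 3-(6-ethyl-2-methoxy-5-methyl-4-oxo-4H-pyran-3-yl)propanoyl chloride | CCc1oc(OC)c(CCC(Cl)=O)c(=O)c1C | intermediate
13 | 3-(6-ethyl-2-methoxy-5-methyl-4-oxo-4H-pyran-3-yl)prop-1-en-1-one (ketene) | CCc1oc(OC)c(CC=C=O)c(=O)c1C | intermediate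
14 | 4-[(6-ethyl-2-methoxy-5-methyl-4-oxo-4H-pyran-3-yl)methyl]-2-(3-methylbut-2-en-1-yl)-3-[(triisopropylsilyl)oxy]cyclobut-2-en-1-one (racemic) | O=C1C(CC=C(C)C)=C(O[Si](C(C)C)(C(C)C)C(C)C)C1Cc1c(OC)oc(CC)c(C)c1=O | intermediate
15 | ethyl pyruvate | CCOC(=O)C(C)=O | starting material
16 | ethyl 2-methyl-1,3-dioxolane-2-carboxylate | CCOC(=O)C1(C)OCCO1 | intermediate
17 | lithium 2-(2-methyl-1,3-dioxolan-2-yl)ethyn-1-olate | [Li+].[O-]C#CC1(C)OCCO1 | intermediate
18 | 2-methyl-2-{[(triisopropylsilyl)oxy]ethynyl}-1,3-dioxolane | CC(C)[Si](C(C)C)(C(C)C)OC#CC1(C)OCCO1 | intermediate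
19 | (Z)-5-(6-ethyl-2-methoxy-5-methyl-4-oxo-4H-pyran-3-yl)-2-(3-methylbut-2-en-1-yl)-3-[(triisopropylsilyl)oxy]penta-1,3-dien-1-one (vinylketene) | O=C=C(CC=C(C)C)/C(O[Si](C(C)C)(C(C)C)C(C)C)=C/Cc1c(OC)oc(CC)c(C)c1=O | intermediate
20 | 2-(2-methyl-1,3-dioxolan-2-yl)-4-(3-methylbut-2-en-1-yl)-3-[(triisopropylsilyl)oxy]-4-{(Z)-3-(6-ethyl-2-methoxy-5-methyl-4-oxo-4H-pyran-3-yl)-1-[(triisopropylsilyl)oxy]prop-1-en-1-yl}cyclobut-2-en-1-one (racemic [2+2] adduct) | O=C1C(C2(C)OCCO2)=C(O[Si](C(C)C)(C(C)C)C(C)C)C1(CC=C(C)C)/C(O[Si](C(C)C)(C(C)C)C(C)C)=C/Cc1c(OC)oc(CC)c(C)c1=O | intermediate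
21 | (3E,5Z)-7-(6-ethyl-2-methoxy-5-methyl-4-oxo-4H-pyran-3-yl)-2-(2-methyl-1,3-dioxolan-2-yl)-4-(3-methylbut-2-en-1-yl)-3,5-bis[(triisopropylsilyl)oxy]hepta-1,3,5-trien-1-one (dienylketene) | O=C=C(C1(C)OCCO1)/C(O[Si](C(C)C)(C(C)C)C(C)C)=C(CC=C(C)C)\C(O[Si](C(C)C)(C(C)C)C(C)C)=C\Cc1c(OC)oc(CC)c(C)c1=O | intermediate
22 | 6-[(6-ethyl-2-methoxy-5-methyl-4-oxo-4H-pyran-3-yl)methyl]-2-(2-methyl-1,3-dioxolan-2-yl)-4-(3-methylbut-2-en-1-yl)-3,5-bis[(triisopropylsilyl)oxy]cyclohexa-2,4-dien-1-one (racemic) | O=C1C(C2(C)OCCO2)=C(O[Si](C(C)C)(C(C)C)C(C)C)C(CC=C(C)C)=C(O[Si](C(C)C)(C(C)C)C(C)C)C1Cc1c(OC)oc(CC)c(C)c1=O | intermediate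
23 | 6-ethyl-3-{[2-hydroxy-3-(2-methyl-1,3-dioxolan-2-yl)-5-(3-methylbut-2-en-1-yl)-4,6-bis(triisopropylsiloxy)phenyl]methyl}-2-methoxy-5-methyl-4H-pyran-4-one | CCc1oc(OC)c(Cc2c(O[Si](C(C)C)(C(C)C)C(C)C)c(CC=C(C)C)c(O[Si](C(C)C)(C(C)C)C(C)C)c(C3(C)OCCO3)c2O)c(=O)c1C | intermediate
24 | 6-ethyl-2-methoxy-5-methyl-3-{[2,4,6-trihydroxy-3-(2-methyl-1,3-dioxolan-2-yl)-5-(3-methylbut-2-en-1-yl)phenyl]methyl}-4H-pyran-4-one (triol ketal) | CCc1oc(OC)c(Cc2c(O)c(CC=C(C)C)c(O)c(C3(C)OCCO3)c2O)c(=O)c1C | intermediate
25 | methylarzanol, 3-{[3-acetyl-2,4,6-trihydroxy-5-(3-methylbut-2-en-1-yl)phenyl]methyl}-6-ethyl-2-methoxy-5-methyl-4H-pyran-4-one | CCc1oc(OC)c(Cc2c(O)c(CC=C(C)C)c(O)c(C(C)=O)c2O)c(=O)c1C | target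

**Step count**

Total step count: 11. Longest linear sequence: 8 steps (steps 1, 2, 3, 4, 5, 7, 10, 11).

**Steps most likely to fail**

Step 10 (benzannulation). The bimolecular [2+2] capture of vinylketene 19 may be slowed by the quaternary ketal carbon on the attacking alkyne carbon. Silyl migration in 18 to a silylketene, self-reaction of 19, or thermal addition of the new phenol to the methoxypyranone could then take over. The fallback re-pairs the same three fragments and sets out from acid 8 and siloxyalkynes 18 and 11. Ketene 13, generated from 8 as in step 7, would be combined with 18 to give the ketal-bearing cyclobutenone F1, so the quaternary carbon goes in during the easier [2+2] step with an unhindered aldoketene. Heating F1 with the slimmer siloxyalkyne 11, whose attacking carbon carries only a CH2 group, should give the regioisomeric bis-silyl ether F2, with the free hydroxyl between the prenyl group and the CH2 bridge. Because all three oxygens end as hydroxyls, F2 should converge on triol ketal 24 under the Bu4NF/AcOH conditions of step 11.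

Step 7 (ketene [2+2]). The pyranone carbonyl oxygen may capture acyl chloride 12 or ketene 13, followed by chloride-induced loss of the O-methyl group, and the aldoketene may dimerize faster than it adds to 11. The fallback sets out from acid 8 and makes no acyl halide. The acid would be dehydrated in the presence of 11 with 2-chloro-1-methylpyridinium iodide and Et3N in toluene at 60 °C, a way of generating ketenes from free acids known from intramolecular ketene cycloadditions. The acyloxypyridinium salt F3 then exists only alongside base and should pass at once to ketene 13, returning to the route at cyclobutenone 14.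

Step 9 (homologation of the ketal ester). The 1,2-shift of the tertiary, doubly oxygenated carbon in the lithium carbenoid may be slow, or the tetrahedral adduct of this electron-poor ester may not collapse, so that little ynolate forms. The fallback sets out from ester 16 and makes the ynolate by oxidizing a lithium acetylide instead of rearranging an ester. Reduction with iBu2AlH at −78 °C would give the aldehyde F4. Dimethyl (1-diazo-2-oxopropyl)phosphonate with K2CO3 in MeOH would convert it into the terminal alkyne F5. Treatment with n-BuLi would give the lithium acetylide F6, which lithium tert-butyl peroxide (LiOOtBu, from tBuOOH and LiN(SiMe3)2) should oxidize to ynolate 17. Silylation with iPr3SiOTf then returns to the route at 18.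

**Further compounds**

F1 | step 10 | 4-[(6-ethyl-2-methoxy-5-methyl-4-oxo-4H-pyran-3-yl)methyl]-2-(2-methyl-1,3-dioxolan-2-yl)-3-[(triisopropylsilyl)oxy]cyclobut-2-en-1-one (racemic) | O=C1C(C2(C)OCCO2)=C(O[Si](C(C)C)(C(C)C)C(C)C)C1Cc1c(OC)oc(CC)c(C)c1=O
F2 | step 10 | 6-ethyl-3-{[2-hydroxy-5-(2-methyl-1,3-dioxolan-2-yl)-3-(3-methylbut-2-en-1-yl)-4,6-bis(triisopropylsiloxy)phenyl]methyl}-2-methoxy-5-methyl-4H-pyran-4-one | CCc1oc(OC)c(Cc2c(O[Si](C(C)C)(C(C)C)C(C)C)c(C3(C)OCCO3)c(O[Si](C(C)C)(C(C)C)C(C)C)c(CC=C(C)C)c2O)c(=O)c1C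
F3 | step 7 | 2-{[3-(6-ethyl-2-methoxy-5-methyl-4-oxo-4H-pyran-3-yl)propanoyl]oxy}-1-methylpyridinium iodide | CCc1oc(OC)c(CCC(=O)Oc2cccc[n+]2C)c(=O)c1C.[I-]
F4 | step 9 | 2-methyl-1,3-dioxolane-2-carbaldehyde | CC1(C=O)OCCO1
F5 | step 9 | 2-ethynyl-2-methyl-1,3-dioxolane | CC1(C#C)OCCO1
F6 | step 9 | lithium (2-methyl-1,3-dioxolan-2-yl)acetylide | [Li+].[C-]#CC1(C)OCCO1
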